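**Plan**

- Retrosynthesis: the O3' benzyl ether is cleaved first. Ring B is then cut at C1'–C6' and C3'–C4' into an acyclic keto ester and 2-pentylpropanedial. The keto ester is cut at the carboxylate O–CH2 bond, and ring A at C1–C6 and C3–C4 (Michael and Dieckmann bonds).
- Enabling feature: in ring B, C1', C2' and C3' carry three adjacent oxygens of which only O1' is acylated, which is the pattern of a 1,3-dihydroxyacetone monoester. C4'–C5'(pentyl)–C6' is a CH–C(alkyl)–CH unit, which is a 2-pentylmalonaldehyde. Both pieces already have the oxidation level of a phenol-forming [3+3] condensation.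
- Forward: ring A is made first (Michael–Dieckmann, aromatisation, 4-O-methylation, saponification) and joined through its carboxylate to 1-(benzyloxy)-3-chloropropan-2-one. Ring B is closed last onto this ester with the dialdehyde made from heptanal. Hydrogenolysis ends the route.
- Stereochemistry: the target is achiral, with no stereocentre and no stereogenic double bond, so nothing has to be controlled.

Key step: step 11

Remark on the chemistry: racemic epichlorohydrin is used, and the transient sp3 centres, tautomers and E/Z isomers of 3, 4, 5, 10, 19 and 20 are taken as they come, because all of them vanish on oxidation or aromatisation.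

**Route**

Step 1
Reactants: 1 methyl acetoacetate; 2 methyl (E)-hex-2-enoate
Product: 4 methyl 2,4-dioxo-6-propylcyclohexane-1-carboxylate, via Michael adduct 3 (not isolated)
Conditions: NaOMe (1.1 equiv), MeOH, reflux; then cold aq. HCl
Reagents that add atoms: none
Why: Tandem Michael addition–Dieckmann (Claisen) cyclisation, in which the acetoacetate anion adds to C3 of the enoate and the methyl ketone enolate of 3 closes onto the distal ester, the acidic 1,3-dione being held as its sodium enolate; this is the classical dihydroresorcylate synthesis.

Step 2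
Reactants: 4 methyl 2,4-dioxo-6-propylcyclohexane-1-carboxylate
Product: 6 methyl 2,4-dihydroxy-6-propylbenzoate, via bromodione 5 (not isolated)
Conditions: Br2 (1.0 equiv), DMF, 0 °C, then 80 °C
Reagents that add atoms: none
Why: Oxidative aromatisation by bromination of the 1,3-dione at C3 followed by enolisation and thermal loss of HBr, a procedure established for the 6-alkyl homologues of this dione ester.

Step 3
Reactants: 6 methyl 2,4-dihydroxy-6-propylbenzoate
Product: 7 methyl 2-hydroxy-4-methoxy-6-propylbenzoate
Conditions: MeI (1.05 equiv), K2CO3 (1.1 equiv), acetone, reflux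
Reagents that add atoms: iodomethane, CI
Why: Williamson ether synthesis that should touch only the 4-OH, because the 2-OH is locked in a hydrogen bond to the ester carbonyl and is the weaker acid, as known for orsellinate esters.

Step 4
Reactants: 7 methyl 2-hydroxy-4-methoxy-6-propylbenzoate
Product: 8 2-hydroxy-4-methoxy-6-propylbenzoic acid
Conditions: KOH (5 equiv), DMSO/H2O, 90 °C; then aq. HCl, 0 °C
Reagents that add atoms: potassium hydroxide, [K+].[OH-]
Why: Saponification of a hindered, hydrogen-bonded ester under forcing base, in which the dianion is stable and cold acidification should avoid decarboxylation of the β-resorcylic acid.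

Step 5
Reactants: 9 epichlorohydrin (racemic)
Product: 10 1-(benzyloxy)-3-chloropropan-2-ol (racemic)
Conditions: BnOH (3 equiv), BF3·OEt2 (2 mol %), 50 °C, slow addition of 9
Reagents that add atoms: benzyl alcohol, OCc1ccccc1
Why: Lewis acid-catalysed epoxide opening by the alcohol at the unsubstituted carbon, with excess alcohol to suppress oligomerisation; the carbinol centre is removed in step 6.

Step 6
Reactants: 10 1-(benzyloxy)-3-chloropropan-2-ol
Product: 11 1-(benzyloxy)-3-chloropropan-2-one
Conditions: Dess–Martin periodinane (1.2 equiv), CH2Cl2, 0 °C to rt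
Reagents that add atoms: none
Why: Dess–Martin oxidation of a secondary alcohol under neutral conditions that leave the benzyl ether and the primary chloride untouched.

Step 7
Reactants: 8 2-hydroxy-4-methoxy-6-propylbenzoic acid; 11 1-(benzyloxy)-3-chloropropan-2-one
Product: 13 3-(benzyloxy)-2-oxopropyl 2-hydroxy-4-methoxy-6-propylbenzoate, via potassium carboxylate 12 (not isolated)
Conditions: KHCO3 (1.2 equiv), DMF, rt to 40 °C
Reagents that add atoms: none
Why: SN2 O-alkylation of a carboxylate by an α-chloro ketone (phenacyl-type ester formation), in which KHCO3 ionises only the carboxylic acid so the hydrogen-bonded phenol stays unalkylated and the hindered carbonyl never has to act as an electrophile.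

Step 8
Reactants: 14 heptanal
Product: 15 1,1-dimethoxyheptane
Conditions: HC(OMe)3 (1.5 equiv), p-TsOH (1 mol %), MeOH, rt
Reagents that add atoms: trimethyl orthoformate, COC(OC)OC; methanol, CO
Why: Acid-catalysed acetalisation driven to completion by the orthoformate as water scavenger.

Step 9
Reactants: 15 1,1-dimethoxyheptane
Product: 17 (E)-3-(dimethylamino)-2-pentylprop-2-enal, via methoxypropeniminium salt 16 (not isolated)
Conditions: POCl3 (2.2 equiv), DMF (6 equiv), 0 °C then 70 °C; ice, aq. K2CO3
Reagents that add atoms: N,N-dimethylformamide, CN(C)C=O; water, O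
Why: Vilsmeier–Haack (Arnold) formylation, in which the acetal loses methanol to its enol ether, the chloroiminium ion formylates the enol ether carbon to give 16, and mild aqueous base hydrolyses the oxygen-bearing terminus to the vinylogous formamide; this is the standard entry to 2-alkyl-3-aminoacroleins.

Step 10
Reactants: 17 (E)-3-(dimethylamino)-2-pentylprop-2-enal
Product: 18 2-pentylpropanedial
Conditions: 2 M aq. NaOH, 80 °C, N2 stream; then aq. HCl to pH 3, 0 °C; used promptly
Reagents that add atoms: sodium hydroxide, [Na+].[OH-]
Why: Addition–elimination hydrolysis of a vinylogous amide with loss of volatile dimethylamine, giving the stable malonaldehyde enolate that is protonated on cold acidification (the product exists largely as its enol).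

Step 11
Reactants: 13 3-(benzyloxy)-2-oxopropyl 2-hydroxy-4-methoxy-6-propylbenzoate; 18 2-pentylpropanedial
Product: 21 3-(benzyloxy)-2-hydroxy-5-pentylphenyl 2-hydroxy-4-methoxy-6-propylbenzoate, via enone aldehyde 19 (not isolated), via cyclohexadienone 20 (not isolated)
Conditions: [C5H10NH2][CH3CO2] (0.3 equiv), 4 Å molecular sieves, MeCN, N2, rt then 60 °C
Reagents that add atoms: none
Why: Proposed new method: piperidine turns 18 into its enaminal/iminium form and 13 into an enamine or enol, so a Knoevenagel-type condensation at one oxygen-bearing CH2 should give enone aldehyde 19, whose double-bond geometry can equilibrate through the dienol; the second CH2 then adds to the remaining formyl group, water is lost to give cyclohexa-2,5-dienone 20, and enolisation at C5' makes the arene with the former ketone carbon as the C2' phenol. The closest known reaction type is the [3+3] phenol synthesis from 1,3-disubstituted acetones (acetonedicarboxylates, dibenzyl ketone) and nitromalonaldehyde, 2-substituted malonaldehydes or vinamidinium salts; new here is a ketone flanked by an ether oxygen and an ester oxygen. Ring B closes by a 6-(enolendo)-exo-trig aldol followed by dehydration. No stereocentre is created, and because 18 is symmetric both orientations of union give the same ring. The step needs chemoselectivity: condensation at carbon without O-to-O acyl shift in the enolate or the new phenol, and without aminolysis of the ester. The di-ortho-substituted, hydrogen-bonded aroyl group, the weakly basic buffered amine salt, the non-nucleophilic solvent and the irreversible aromatisation should secure this, and the acyl group sits on the less hindered terminal oxygen, where equilibration would also leave it.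

Step 12
Reactants: 21 3-(benzyloxy)-2-hydroxy-5-pentylphenyl 2-hydroxy-4-methoxy-6-propylbenzoate
Product: 22 Peruvinide C (2,3-dihydroxy-5-pentylphenyl 2-hydroxy-4-methoxy-6-propylbenzoate)
Conditions: H2 (1 atm), Pd/C, EtOAc, rt
Reagents that add atoms: none
Why: Catalytic hydrogenolysis of the benzyl aryl ether under neutral conditions, which should leave the aryl ester and methyl ether intact and avoid base-promoted acyl migration in the catechol monoester.

**Compound list**

1 | methyl acetoacetate | CC(=O)CC(=O)OC | starting material
2 | methyl (E)-hex-2-enoate | CCC/C=C/C(=O)OC | starting material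
3 | dimethyl 2-acetyl-3-propylpentanedioate (Michael adduct, racemic diastereomer mixture, not isolated) | CCCC(CC(=O)OC)C(C(C)=O)C(=O)OC | intermediate
4 | methyl 2,4-dioxo-6-propylcyclohexane-1-carboxylate (racemic, diastereomers and enol tautomers) | CCCC1CC(=O)CC(=O)C1C(=O)OC | intermediate
5 | methyl 3-bromo-2,4-dioxo-6-propylcyclohexane-1-carboxylate (stereoisomer mixture, not isolated) | CCCC1CC(=O)C(Br)C(=O)C1C(=O)OC | intermediate
6 | methyl 2,4-dihydroxy-6-propylbenzoate | CCCc1cc(O)cc(O)c1C(=O)OC | intermediate
7 | methyl 2-hydroxy-4-methoxy-6-propylbenzoate | CCCc1cc(OC)cc(O)c1C(=O)OC | intermediate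
8 | 2-hydroxy-4-methoxy-6-propylbenzoic acid | CCCc1cc(OC)cc(O)c1C(=O)O | intermediate
9 | epichlorohydrin (racemic) | ClCC1CO1 | starting material
10 | 1-(benzyloxy)-3-chloropropan-2-ol (racemic) | OC(CCl)COCc1ccccc1 | intermediate
11 | 1-(benzyloxy)-3-chloropropan-2-one | O=C(CCl)COCc1ccccc1 | intermediate
12 | potassium 2-hydroxy-4-methoxy-6-propylbenzoate (not isolated) | CCCc1cc(OC)cc(O)c1C(=O)[O-].[K+] | intermediate
13 | 3-(benzyloxy)-2-oxopropyl 2-hydroxy-4-methoxy-6-propylbenzoate | CCCc1cc(OC)cc(O)c1C(=O)OCC(=O)COCc1ccccc1 | intermediate
14 | heptanal | CCCCCCC=O | starting material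
15 | 1,1-dimethoxyheptane | CCCCCCC(OC)OC | intermediate
16 | N-(3-methoxy-2-pentylprop-2-en-1-ylidene)-N-methylmethanaminium dichlorophosphate (geometry undefined, not isolated) | CCCCCC(=COC)C=[N+](C)C.[O-]P(=O)(Cl)Cl | intermediate
17 | (E)-3-(dimethylamino)-2-pentylprop-2-enal | CCCCC/C(C=O)=C\N(C)C | intermediate
18 | 2-pentylpropanedial (in equilibrium with its enol) | CCCCCC(C=O)C=O | intermediate
19 | 1-(benzyloxy)-5-formyl-2-oxodec-3-en-3-yl 2-hydroxy-4-methoxy-6-propylbenzoate (E/Z mixture, racemic, not isolated) | CCCCCC(C=O)C=C(OC(=O)c1c(O)cc(OC)cc1CCC)C(=O)COCc1ccccc1 | intermediate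
20 | 5-(benzyloxy)-6-oxo-3-pentylcyclohexa-1,4-dien-1-yl 2-hydroxy-4-methoxy-6-propylbenzoate (racemic, not isolated) | CCCCCC1C=C(OCc2ccccc2)C(=O)C(OC(=O)c2c(O)cc(OC)cc2CCC)=C1 | intermediate
21 | 3-(benzyloxy)-2-hydroxy-5-pentylphenyl 2-hydroxy-4-methoxy-6-propylbenzoate | CCCCCc1cc(OCc2ccccc2)c(O)c(OC(=O)c2c(O)cc(OC)cc2CCC)c1 | intermediate
22 | Peruvinide C, 2,3-dihydroxy-5-pentylphenyl 2-hydroxy-4-methoxy-6-propylbenzoate | CCCCCc1cc(O)c(O)c(OC(=O)c2c(O)cc(OC)cc2CCC)c1 | target

**Step count and risks**

Total steps: 12. Longest linear sequence: 7 steps (1, 2, 3, 4, 7, 11, 12).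

Steps most likely to fail:

1. Step 11 (the unprecedented condensation). The α-acyloxy ketone may self-condense or shift its acyl group faster than it condenses with the weakly electrophilic alkylmalonaldehyde, or the second, ring-closing aldol may stall at the open-chain stage. The fallback uses known chemistry, sets out from acid 8 and comes back at target 22, replacing steps 11 and 12. Commercial 5-bromo-2,3-dihydroxybenzaldehyde would be benzylated on both oxygens (BnBr, K2CO3, DMF) to 2,3-bis(benzyloxy)-5-bromobenzaldehyde F1. Negishi coupling with C5H11ZnBr (Pd(dppf)Cl2 cat., THF, 50 °C) would give 2,3-bis(benzyloxy)-5-pentylbenzaldehyde F2. Baeyer–Villiger oxidation (mCPBA, CH2Cl2) would give 2,3-bis(benzyloxy)-5-pentylphenyl formate F3, and methanolysis (cat. K2CO3, MeOH) would give 2,3-bis(benzyloxy)-5-pentylphenol F4. Mixed-anhydride depside esterification of F4 with 8 ((CF3CO)2O, toluene, rt) would give 2,3-bis(benzyloxy)-5-pentylphenyl 2-hydroxy-4-methoxy-6-propylbenzoate F5. Hydrogenolysis of both benzyl ethers (H2, Pd/C, EtOAc) would then deliver 22.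

2. Step 2. Nuclear bromination of the electron-rich resorcylate may compete with dehydrobromination, so that aromatisation stops short or gives ring-brominated mixtures. The fallback sets out from 4 and comes back at 6. Excess Br2 in AcOH would drive both aromatisation and ring bromination to completion, giving methyl 3,5-dibromo-2,4-dihydroxy-6-propylbenzoate F6. Hydrogenolysis of both C–Br bonds (H2, Pd/C, NaOAc, MeOH) would return 6.

3. Step 9. Formylation of the enol ether may be outrun by acid-promoted self-condensation or chlorination of the liberated aldehyde equivalents. The fallback sets out from 15 and comes back at 18, replacing steps 9 and 10. Acetal 15 would be cracked to 1-methoxyhept-1-ene F7 (cat. p-TsOH, quinoline, distillation of methanol). Trimethyl orthoformate would be added across the enol ether (cat. BF3·OEt2, 0 °C) to give 1,1,3,3-tetramethoxy-2-pentylpropane F8. Hydrolysis of both acetals (1 M HCl, THF, rt) would give 18.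

**Further compounds**

F1 | step 11 | 2,3-bis(benzyloxy)-5-bromobenzaldehyde | O=Cc1cc(Br)cc(OCc2ccccc2)c1OCc1ccccc1
F2 | step 11 | 2,3-bis(benzyloxy)-5-pentylbenzaldehyde | CCCCCc1cc(C=O)c(OCc2ccccc2)c(OCc2ccccc2)c1
F3 | step 11 | 2,3-bis(benzyloxy)-5-pentylphenyl formate | CCCCCc1cc(OC=O)c(OCc2ccccc2)c(OCc2ccccc2)c1
F4 | step 11 | 2,3-bis(benzyloxy)-5-pentylphenol | CCCCCc1cc(O)c(OCc2ccccc2)c(OCc2ccccc2)c1
F5 | step 11 | 2,3-bis(benzyloxy)-5-pentylphenyl 2-hydroxy-4-methoxy-6-propylbenzoate | CCCCCc1cc(OCc2ccccc2)c(OCc2ccccc2)c(OC(=O)c2c(O)cc(OC)cc2CCC)c1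
F6 | step 2 | methyl 3,5-dibromo-2,4-dihydroxy-6-propylbenzoate | CCCc1c(Br)c(O)c(Br)c(O)c1C(=O)OC
F7 | step 9 | 1-methoxyhept-1-ene (E/Z mixture) | CCCCCC=COC
F8 | step 9 | 1,1,3,3-tetramethoxy-2-pentylpropane | CCCCCC(C(OC)OC)C(OC)OC
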